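**Retrosynthetic overview** (labdane-type numbering: decalin C1–C10; C17 = carboxyl carbon on C8; C11–C14 = chain on C9; C18/C19 on C4; C20 = methyl on C10)
1. Endgame: the C17 acid is freed last from a tert-butyl ester; the C11–C12 single bond comes from hydrogenation of a C11=C12 alkene made by Wittig reaction of a C11 aldehyde with a C12–C14 ylide from (2S)-3-bromo-2-methylpropan-1-ol (source of C13).
2. Enabling feature: the C7=C8 enoate is the conjugated isomer of a C6=C7 alkene with H on C8. With the alkene transposed, ring B (C5–C6–C7–C8–C9–C10) is a Diels–Alder retron: diene C5=C6–C7=C8 (ester on C8), dienophile C9=C10, and the four ring A carbons C1–C4 as tether.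
3. Key disconnection: intramolecular Diels–Alder reaction of acyclic trienimide 14 (C11 as acyl carbon carrying (4S)-4-benzyloxazolidin-2-one). One operation forms C5–C10 and C8–C9, closes both rings and sets C5, C9 and C10.
4. Trienimide 14 comes from 2,2-dimethylpent-4-enal (C1–C5, C18, C19) by vinylogous Horner–Wadsworth–Emmons olefination (C5=C6) and B-alkyl Suzuki–Miyaura coupling (C1–C10) with the (E)-enol triflate of ethyl acetoacetate (C9, C10, C11, C20).
5. Ring order: rings A and B are formed together in step 7; no ring is made before or after it.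

Key step: step 7

Remark: compounds 22 to 24 are drawn with the (Z)-C11=C12 geometry expected from a non-stabilised ylide; the (E) isomer would converge on the same compound 25 in step 14.

**Step 1**
Reactants: 1 tert-butyl (2E)-4-bromobut-2-enoate; 2 triethyl phosphite
Product: 3 tert-butyl (2E)-4-(diethoxyphosphoryl)but-2-enoate
Conditions: neat, 120 °C, bromoethane distilled off
Reagents that add atoms: none
Why: Michaelis–Arbuzov reaction, in which SN2 attack of phosphorus on the primary allylic bromide and dealkylation of the phosphonium salt by bromide give the allylic phosphonate with the (E)-enoate unchanged.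

**Step 2**
Reactants: 3 tert-butyl (2E)-4-(diethoxyphosphoryl)but-2-enoate; 4 2,2-dimethylpent-4-enal
Product: 6 tert-butyl (2E,4E)-6,6-dimethylnona-2,4,8-trienoate, via lithiated phosphonate 5 (not isolated)
Conditions: LiN(SiMe3)2, THF, −78 °C; then 4, −78 °C to 0 °C
Reagents that add atoms: none
Why: vinylogous Horner–Wadsworth–Emmons olefination, in which anion 5 adds through the carbon next to phosphorus to the non-enolisable aldehyde and loss of phosphate gives the (4E)-alkene (future C5=C6) beside the retained (2E)-alkene (future C7=C8).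

**Step 3**
Reactants: 7 ethyl 3-oxobutanoate
Product: 8 ethyl (2E)-3-{[(trifluoromethyl)sulfonyl]oxy}but-2-enoate
Conditions: Tf2O, aqueous Me4NOH, hexane, 5 °C to rt
Reagents that add atoms: trifluoromethanesulfonic anhydride, O=S(=O)(OS(=O)(=O)C(F)(F)F)C(F)(F)F
Why: O-triflation of the β-keto ester enolate, in which the non-chelating tetramethylammonium counter-ion favours the (E)-enol triflate (triflate trans to the ester) and so fixes the later (E)-C9=C10 geometry.

**Step 4**
Reactants: 6 tert-butyl (2E,4E)-6,6-dimethylnona-2,4,8-trienoate; 8 ethyl (2E)-3-{[(trifluoromethyl)sulfonyl]oxy}but-2-enoate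
Product: 10 1-tert-butyl 12-ethyl (2E,4E,10E)-6,6,10-trimethyldodeca-2,4,10-trienedioate, via alkylborane 9 (not isolated)
Conditions: 9-BBN-H, THF, 0 °C to rt; then 8, PdCl2(dppf) (dppf = Fe(C5H4PPh2)2, 5 mol %), aqueous K3PO4, DMF, rt to 50 °C
Reagents that add atoms: none
Why: anti-Markovnikov hydroboration of the only monosubstituted alkene followed by B-alkyl Suzuki–Miyaura coupling, which replaces the triflate with retention of alkene geometry and so places the C20 methyl group cis to the ester carbon C11.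

**Step 5**
Reactants: 10 1-tert-butyl 12-ethyl (2E,4E,10E)-6,6,10-trimethyldodeca-2,4,10-trienedioate
Product: 11 (2E,8E,10E)-12-tert-butoxy-3,7,7-trimethyl-12-oxododeca-2,8,10-trienoic acid
Conditions: LiOH·H2O, THF/MeOH/H2O, 40 °C; then 1 M HCl to pH 3, 0 °C
Reagents that add atoms: lithium hydroxide, [Li+].[OH-]
Why: saponification (acyl–oxygen cleavage by hydroxide) distinguishes the ethyl ester from the tert-butyl ester, which is shielded against attack at its carbonyl group.

**Step 6**
Reactants: 11 (2E,8E,10E)-12-tert-butoxy-3,7,7-trimethyl-12-oxododeca-2,8,10-trienoic acid; 12 (4S)-4-benzyl-1,3-oxazolidin-2-one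
Product: 14 tert-butyl (2E,4E,10E)-12-[(4S)-4-benzyl-2-oxo-1,3-oxazolidin-3-yl]-6,6,10-trimethyl-12-oxododeca-2,4,10-trienoate, via mixed pivalic anhydride 13 (not isolated)
Conditions: pivaloyl chloride, Et3N, THF, −20 °C; then LiCl, 12, −20 °C to rt
Reagents that add atoms: none
Why: N-acylation of the oxazolidinone through the mixed pivalic anhydride under LiCl/Et3N activation, the nucleophile attacking the unhindered enoyl carbonyl and both alkene geometries staying intact.

**Step 7**
Reactants: 14 tert-butyl (2E,4E,10E)-12-[(4S)-4-benzyl-2-oxo-1,3-oxazolidin-3-yl]-6,6,10-trimethyl-12-oxododeca-2,4,10-trienoate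
Product: 15 tert-butyl (1S,2S,4aS,8aS)-1-{[(4S)-4-benzyl-2-oxo-1,3-oxazolidin-3-yl]carbonyl}-5,5,8a-trimethyl-1,2,4a,5,6,7,8,8a-octahydronaphthalene-2-carboxylate
Conditions: Me2AlCl (2.0 equiv), CH2Cl2, −30 °C to 0 °C; aqueous HCl work-up
Reagents that add atoms: none
Why: Me2AlCl turns the imide into the cationic bidentate chelate [imide·AlMe2]+ with an s-cis enoyl unit, and the tethered (E,E)-dienoate then adds across C9=C10 in a concerted but asynchronous intramolecular [4+2] cycloaddition (type 1 intramolecular Diels–Alder reaction). The closest known reaction type is the Me2AlCl-promoted cyclisation of (2E,7E,9E)-deca-2,7,9-trienoyl oxazolidinones to trans-fused octalins under auxiliary control. Ring B is closed as the new cyclohexene by the C8–C9 bond together with the C5–C10 bond (both σ-bonds of the [4+2] lie in this ring), and ring A is closed in the same event as the six-membered tether ring by the C5–C10 bond (C1–C4 is the four-carbon tether of a 1,7,9-decatriene). C9 and C10 are set relative to each other by the (E)-dienophile geometry (C20 methyl cis to the acyl carbon C11), C5 by the (E)-C5=C6 bond combined with the endo transition state (acyl group under the diene and tether exo, hence the trans ring fusion), C8 (temporary) by the (E)-C7=C8 bond, and the absolute sense by the benzyl group of the (4S)-auxiliary, which covers the Cα-re face of the chelate so that the diene adds to the Cα-si face. The step needs endo over exo selectivity, π-facial selectivity and enough reactivity from an ester-bearing diene toward a trisubstituted dienophile; the rigid chelate and the exo-placed tether should secure the first two, and the cationic activation, the Thorpe–Ingold effect of the C4 gem-dimethyl group and the intramolecularity the third.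

**Step 8**
Reactants: 15 tert-butyl (1S,2S,4aS,8aS)-1-{[(4S)-4-benzyl-2-oxo-1,3-oxazolidin-3-yl]carbonyl}-5,5,8a-trimethyl-1,2,4a,5,6,7,8,8a-octahydronaphthalene-2-carboxylate
Product: 16 tert-butyl (1S,2S,4aS,8aS)-1-(hydroxymethyl)-5,5,8a-trimethyl-1,2,4a,5,6,7,8,8a-octahydronaphthalene-2-carboxylate
Conditions: LiBH4, MeOH (1 equiv), THF, 0 °C; aqueous NaOH work-up
Reagents that add atoms: none
Why: reductive cleavage of the N-acyl oxazolidinone, in which borohydride attacks the exocyclic imide carbonyl to give the primary alcohol and the free auxiliary while the tert-butyl ester and the ring alkene do not react with LiBH4 at 0 °C.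

**Step 9**
Reactants: 16 tert-butyl (1S,2S,4aS,8aS)-1-(hydroxymethyl)-5,5,8a-trimethyl-1,2,4a,5,6,7,8,8a-octahydronaphthalene-2-carboxylate
Product: 17 tert-butyl (1S,2S,4aS,8aS)-1-formyl-5,5,8a-trimethyl-1,2,4a,5,6,7,8,8a-octahydronaphthalene-2-carboxylate
Conditions: Dess–Martin periodinane, pyridine, CH2Cl2, 0 °C to rt
Reagents that add atoms: none
Why: Dess–Martin oxidation converts the primary alcohol into the aldehyde under buffered, non-basic conditions that leave the epimerisable centres C8 and C9 untouched.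

**Step 10**
Reactants: 18 (2S)-3-bromo-2-methylpropan-1-ol; 19 triphenylphosphine
Product: 20 [(2S)-3-hydroxy-2-methylpropyl]triphenylphosphonium bromide
Conditions: MeCN, reflux
Reagents that add atoms: none
Why: SN2 quaternisation of triphenylphosphine by the primary bromide, which does not touch the stereocentre that becomes C13.

**Step 11**
Reactants: 17 tert-butyl (1S,2S,4aS,8aS)-1-formyl-5,5,8a-trimethyl-1,2,4a,5,6,7,8,8a-octahydronaphthalene-2-carboxylate; 20 [(2S)-3-hydroxy-2-methylpropyl]triphenylphosphonium bromide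
Product: 22 tert-butyl (1S,2S,4aS,8aR)-1-[(1Z,3R)-4-hydroxy-3-methylbut-1-en-1-yl]-5,5,8a-trimethyl-1,2,4a,5,6,7,8,8a-octahydronaphthalene-2-carboxylate, via oxido ylide 21 (not isolated)
Conditions: 20 (1.5 equiv), NaN(SiMe3)2 (3.0 equiv), THF, −78 °C to 0 °C; then 17, −78 °C to rt; aqueous NH4Cl
Reagents that add atoms: none
Why: Wittig olefination with a non-stabilised γ-oxido ylide (the alkoxide formed by the first equivalent of base serves as its own protection) builds the C11=C12 bond and brings in C13 with its configuration unchanged.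

**Step 12**
Reactants: 22 tert-butyl (1S,2S,4aS,8aR)-1-[(1Z,3R)-4-hydroxy-3-methylbut-1-en-1-yl]-5,5,8a-trimethyl-1,2,4a,5,6,7,8,8a-octahydronaphthalene-2-carboxylate
Product: 23 tert-butyl (1S,2S,4aS,8aR)-5,5,8a-trimethyl-1-[(1Z,3R)-3-methyl-4-(2-methylpropanoyloxy)but-1-en-1-yl]-1,2,4a,5,6,7,8,8a-octahydronaphthalene-2-carboxylate
Conditions: 2-methylpropanoyl chloride, pyridine, DMAP (cat.), CH2Cl2, 0 °C
Reagents that add atoms: 2-methylpropanoyl chloride, CC(C)C(Cl)=O
Why: nucleophile-catalysed O-acylation (acylpyridinium intermediate) of the unhindered primary alcohol installs the isobutyrate.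

**Step 13**
Reactants: 23 tert-butyl (1S,2S,4aS,8aR)-5,5,8a-trimethyl-1-[(1Z,3R)-3-methyl-4-(2-methylpropanoyloxy)but-1-en-1-yl]-1,2,4a,5,6,7,8,8a-octahydronaphthalene-2-carboxylate
Product: 24 tert-butyl (1R,4aS,8aS)-5,5,8a-trimethyl-1-[(1Z,3R)-3-methyl-4-(2-methylpropanoyloxy)but-1-en-1-yl]-1,4,4a,5,6,7,8,8a-octahydronaphthalene-2-carboxylate
Conditions: DBU, toluene, 80 °C
Reagents that add atoms: none
Why: base-mediated prototropic isomerisation through the extended ester enolate moves the C6=C7 alkene into conjugation as C7=C8, driven by conjugation, higher alkene substitution and release of the 1,3-diaxial contact between the C8 ester and the C20 methyl group, while the non-acidic C9–H keeps its configuration.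

**Step 14**
Reactants: 24 tert-butyl (1R,4aS,8aS)-5,5,8a-trimethyl-1-[(1Z,3R)-3-methyl-4-(2-methylpropanoyloxy)but-1-en-1-yl]-1,4,4a,5,6,7,8,8a-octahydronaphthalene-2-carboxylate
Product: 25 tert-butyl (1R,4aS,8aS)-5,5,8a-trimethyl-1-[(3R)-3-methyl-4-(2-methylpropanoyloxy)butyl]-1,4,4a,5,6,7,8,8a-octahydronaphthalene-2-carboxylate
Conditions: H2 (3 atm), RhCl(PPh3)3 (10 mol %), toluene/EtOH, rt
Reagents that add atoms: none
Why: homogeneous hydrogenation with RhCl(PPh3)3 is selective for the disubstituted, non-conjugated C11=C12 alkene over the trisubstituted, conjugated and hindered C7=C8 alkene, and it removes the Z/E question.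

**Step 15**
Reactants: 25 tert-butyl (1R,4aS,8aS)-5,5,8a-trimethyl-1-[(3R)-3-methyl-4-(2-methylpropanoyloxy)butyl]-1,4,4a,5,6,7,8,8a-octahydronaphthalene-2-carboxylate
Product: 26 (1R,4aS,8aS)-5,5,8a-trimethyl-1-[(3R)-3-methyl-4-(2-methylpropanoyloxy)butyl]-1,4,4a,5,6,7,8,8a-octahydronaphthalene-2-carboxylic acid
Conditions: TFA/CH2Cl2 (1:4), 0 °C to rt
Reagents that add atoms: none
Why: acid-mediated alkyl–oxygen cleavage of the tert-butyl ester (tert-butyl cation lost as isobutene) frees the C17 carboxylic acid, to which the primary isobutyrate and the conjugated alkene are inert.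

**Compound list**
1 | tert-butyl (2E)-4-bromobut-2-enoate | CC(C)(C)OC(=O)/C=C/CBr | starting material
2 | triethyl phosphite | CCOP(OCC)OCC | starting material
3 | tert-butyl (2E)-4-(diethoxyphosphoryl)but-2-enoate | CCOP(=O)(OCC)C/C=C/C(=O)OC(C)(C)C | intermediate
4 | 2,2-dimethylpent-4-enal | C=CCC(C)(C)C=O | starting material
5 | lithium (2E)-4-tert-butoxy-1-(diethoxyphosphoryl)-4-oxobut-2-en-1-ide (lithiated phosphonate) | [Li+].CCOP(=O)(OCC)[CH-]/C=C/C(=O)OC(C)(C)C | intermediate
6 | tert-butyl (2E,4E)-6,6-dimethylnona-2,4,8-trienoate | C=CCC(C)(C)/C=C/C=C/C(=O)OC(C)(C)C | intermediate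
7 | ethyl 3-oxobutanoate | CCOC(=O)CC(C)=O | starting material
8 | ethyl (2E)-3-{[(trifluoromethyl)sulfonyl]oxy}but-2-enoate | CCOC(=O)/C=C(\C)OS(=O)(=O)C(F)(F)F | intermediate
9 | tert-butyl (2E,4E)-9-(9-borabicyclo[3.3.1]nonan-9-yl)-6,6-dimethylnona-2,4-dienoate (alkylborane) | CC(C)(C)OC(=O)/C=C/C=C/C(C)(C)CCCB1C2CCCC1CCC2 | intermediate
10 | 1-tert-butyl 12-ethyl (2E,4E,10E)-6,6,10-trimethyldodeca-2,4,10-trienedioate | CCOC(=O)/C=C(\C)CCCC(C)(C)/C=C/C=C/C(=O)OC(C)(C)C | intermediate
11 | (2E,8E,10E)-12-tert-butoxy-3,7,7-trimethyl-12-oxododeca-2,8,10-trienoic acid | OC(=O)/C=C(\C)CCCC(C)(C)/C=C/C=C/C(=O)OC(C)(C)C | intermediate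
12 | (4S)-4-benzyl-1,3-oxazolidin-2-one | O=C1N[C@@H](Cc2ccccc2)CO1 | starting material
13 | (2E,8E,10E)-12-tert-butoxy-3,7,7-trimethyl-12-oxododeca-2,8,10-trienoic 2,2-dimethylpropanoic anhydride (mixed pivalic anhydride) | CC(C)(C)C(=O)OC(=O)/C=C(\C)CCCC(C)(C)/C=C/C=C/C(=O)OC(C)(C)C | intermediate
14 | tert-butyl (2E,4E,10E)-12-[(4S)-4-benzyl-2-oxo-1,3-oxazolidin-3-yl]-6,6,10-trimethyl-12-oxododeca-2,4,10-trienoate | O=C(/C=C(\C)CCCC(C)(C)/C=C/C=C/C(=O)OC(C)(C)C)N1[C@@H](Cc2ccccc2)COC1=O | intermediate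
15 | tert-butyl (1S,2S,4aS,8aS)-1-{[(4S)-4-benzyl-2-oxo-1,3-oxazolidin-3-yl]carbonyl}-5,5,8a-trimethyl-1,2,4a,5,6,7,8,8a-octahydronaphthalene-2-carboxylate | O=C(N1[C@@H](Cc2ccccc2)COC1=O)[C@H]3[C@@H](C(=O)OC(C)(C)C)C=C[C@H]4C(C)(C)CCC[C@]34C | intermediate
16 | tert-butyl (1S,2S,4aS,8aS)-1-(hydroxymethyl)-5,5,8a-trimethyl-1,2,4a,5,6,7,8,8a-octahydronaphthalene-2-carboxylate | OC[C@H]1[C@@H](C(=O)OC(C)(C)C)C=C[C@H]2C(C)(C)CCC[C@]12C | intermediate
17 | tert-butyl (1S,2S,4aS,8aS)-1-formyl-5,5,8a-trimethyl-1,2,4a,5,6,7,8,8a-octahydronaphthalene-2-carboxylate | O=C[C@H]1[C@@H](C(=O)OC(C)(C)C)C=C[C@H]2C(C)(C)CCC[C@]12C | intermediate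
18 | (2S)-3-bromo-2-methylpropan-1-ol | OC[C@H](C)CBr | starting material
19 | triphenylphosphine | c1ccc(cc1)P(c1ccccc1)c1ccccc1 | starting material
20 | [(2S)-3-hydroxy-2-methylpropyl]triphenylphosphonium bromide | OC[C@H](C)C[P+](c1ccccc1)(c1ccccc1)c1ccccc1.[Br-] | intermediate
21 | sodium (2S)-2-methyl-3-(triphenyl-λ5-phosphanylidene)propan-1-olate (oxido ylide) | [Na+].[O-]C[C@H](C)C=P(c1ccccc1)(c1ccccc1)c1ccccc1 | intermediate
22 | tert-butyl (1S,2S,4aS,8aR)-1-[(1Z,3R)-4-hydroxy-3-methylbut-1-en-1-yl]-5,5,8a-trimethyl-1,2,4a,5,6,7,8,8a-octahydronaphthalene-2-carboxylate | OC[C@H](C)/C=C\[C@H]1[C@@H](C(=O)OC(C)(C)C)C=C[C@H]2C(C)(C)CCC[C@]12C | intermediate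
23 | tert-butyl (1S,2S,4aS,8aR)-5,5,8a-trimethyl-1-[(1Z,3R)-3-methyl-4-(2-methylpropanoyloxy)but-1-en-1-yl]-1,2,4a,5,6,7,8,8a-octahydronaphthalene-2-carboxylate | CC(C)C(=O)OC[C@H](C)/C=C\[C@H]1[C@@H](C(=O)OC(C)(C)C)C=C[C@H]2C(C)(C)CCC[C@]12C | intermediate
24 | tert-butyl (1R,4aS,8aS)-5,5,8a-trimethyl-1-[(1Z,3R)-3-methyl-4-(2-methylpropanoyloxy)but-1-en-1-yl]-1,4,4a,5,6,7,8,8a-octahydronaphthalene-2-carboxylate | CC(C)C(=O)OC[C@H](C)/C=C\[C@H]1C(C(=O)OC(C)(C)C)=CC[C@H]2C(C)(C)CCC[C@]12C | intermediate
25 | tert-butyl (1R,4aS,8aS)-5,5,8a-trimethyl-1-[(3R)-3-methyl-4-(2-methylpropanoyloxy)butyl]-1,4,4a,5,6,7,8,8a-octahydronaphthalene-2-carboxylate | CC(C)C(=O)OC[C@H](C)CC[C@H]1C(C(=O)OC(C)(C)C)=CC[C@H]2C(C)(C)CCC[C@]12C | intermediate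
26 | (1R,4aS,8aS)-5,5,8a-trimethyl-1-[(3R)-3-methyl-4-(2-methylpropanoyloxy)butyl]-1,4,4a,5,6,7,8,8a-octahydronaphthalene-2-carboxylic acid | CC(C)C(=O)OC[C@H](C)CC[C@H]1C(C(=O)O)=CC[C@H]2C(C)(C)CCC[C@]12C | target

**Step count**
Total step count: 15.
Longest linear sequence: 13 steps (steps 1, 2, 4, 5, 6, 7, 8, 9, 11, 12, 13, 14, 15; compounds 1 → 3 → 6 → 10 → 11 → 14 → 15 → 16 → 17 → 22 → 23 → 24 → 25 → 26).

**Steps most likely to fail**

Step 7. The Lewis acid may be bound by, or may cleave, the tert-butyl dienoate, which would leave the diene too electron-poor to add to the hindered trisubstituted dienophile. The developing 1,3-diaxial contact between the C20 methyl group and the axial methyl group on C4 may also erode the endo (trans-fusion) preference. The fallback replaces the metal-bound auxiliary by iminium-ion catalysis. It sets out from trienoate 6, whose alkylborane 9 is coupled (PdCl2(dppf), K3PO4, DMF/H2O) with (E)-3-iodobut-2-en-1-ol to give tert-butyl (2E,4E,10E)-12-hydroxy-6,6,10-trimethyldodeca-2,4,10-trienoate F1. MnO2 in CH2Cl2 should oxidise the allylic alcohol to tert-butyl (2E,4E,10E)-6,6,10-trimethyl-12-oxododeca-2,4,10-trienoate F2. The trienal is then cyclised with the trifluoroacetate salt of (2S,5S)-5-benzyl-2-tert-butyl-3-methylimidazolidin-4-one (20 mol %) in MeCN/H2O at 5 °C. The benzyl group of the (E)-iminium ion covers the same Cα-re face as the auxiliary, and the cycloadduct is aldehyde 17, where the route is rejoined (compounds 10 to 16 are bypassed).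

Step 11. The basic oxido ylide may deprotonate the hindered aldehyde at C9 (or the ester at C8) instead of adding to the carbonyl group, which would give low conversion and epimerisation at C9. The fallback replaces olefination by a C(sp3)–C(sp3) cross-coupling, which also makes the hydrogenation unnecessary. It sets out from alcohol 16, which with I2, PPh3 and imidazole (toluene, 60 °C) should give tert-butyl (1S,2S,4aS,8aS)-1-(iodomethyl)-5,5,8a-trimethyl-1,2,4a,5,6,7,8,8a-octahydronaphthalene-2-carboxylate F3. Separately, 18 is acylated (2-methylpropanoyl chloride, pyridine) to (2S)-3-bromo-2-methylpropyl 2-methylpropanoate F4, which with zinc dust and LiCl in THF gives bromo[(2S)-2-methyl-3-(2-methylpropanoyloxy)propyl]zinc F5. Negishi coupling of F3 with F5 (Pd2(dba)3, P(c-C5H9)3, N-methylimidazole, THF/NMP, 80 °C) should give tert-butyl (1S,2S,4aS,8aR)-5,5,8a-trimethyl-1-[(3R)-3-methyl-4-(2-methylpropanoyloxy)butyl]-1,2,4a,5,6,7,8,8a-octahydronaphthalene-2-carboxylate F6. DBU in toluene at 80 °C (as in step 13) moves the ring alkene into conjugation, and the route is rejoined at 25.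

Step 8. Hydride may attack the ring (carbamate) carbonyl of the crowded imide and open the oxazolidinone instead of releasing it, or the reduction may be slow enough for the ester to react. The fallback transfers the acyl group to sulfur and reduces at the aldehyde level. It sets out from 15: LiSEt (from EtSH and n-BuLi, THF, 0 °C) should displace the auxiliary to give tert-butyl (1S,2S,4aS,8aS)-1-[(ethylsulfanyl)carbonyl]-5,5,8a-trimethyl-1,2,4a,5,6,7,8,8a-octahydronaphthalene-2-carboxylate F7. Fukuyama reduction (Et3SiH, Pd/C, acetone, rt) then gives aldehyde 17 directly, where the route is rejoined (16 and step 9 are bypassed).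

**Further compounds**
F1 | step 7 | tert-butyl (2E,4E,10E)-12-hydroxy-6,6,10-trimethyldodeca-2,4,10-trienoate | OC/C=C(\C)CCCC(C)(C)/C=C/C=C/C(=O)OC(C)(C)C
F2 | step 7 | tert-butyl (2E,4E,10E)-6,6,10-trimethyl-12-oxododeca-2,4,10-trienoate | O=C/C=C(\C)CCCC(C)(C)/C=C/C=C/C(=O)OC(C)(C)C
F3 | step 11 | tert-butyl (1S,2S,4aS,8aS)-1-(iodomethyl)-5,5,8a-trimethyl-1,2,4a,5,6,7,8,8a-octahydronaphthalene-2-carboxylate | IC[C@H]1[C@@H](C(=O)OC(C)(C)C)C=C[C@H]2C(C)(C)CCC[C@]12C
F4 | step 11 | (2S)-3-bromo-2-methylpropyl 2-methylpropanoate | CC(C)C(=O)OC[C@H](C)CBr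
F5 | step 11 | bromo[(2S)-2-methyl-3-(2-methylpropanoyloxy)propyl]zinc | CC(C)C(=O)OC[C@H](C)C[Zn]Br
F6 | step 11 | tert-butyl (1S,2S,4aS,8aR)-5,5,8a-trimethyl-1-[(3R)-3-methyl-4-(2-methylpropanoyloxy)butyl]-1,2,4a,5,6,7,8,8a-octahydronaphthalene-2-carboxylate | CC(C)C(=O)OC[C@H](C)CC[C@H]1[C@@H](C(=O)OC(C)(C)C)C=C[C@H]2C(C)(C)CCC[C@]12C
F7 | step 8 | tert-butyl (1S,2S,4aS,8aS)-1-[(ethylsulfanyl)carbonyl]-5,5,8a-trimethyl-1,2,4a,5,6,7,8,8a-octahydronaphthalene-2-carboxylate | CCSC(=O)[C@H]1[C@@H](C(=O)OC(C)(C)C)C=C[C@H]2C(C)(C)CCC[C@]12C
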